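**Retrosynthetic overview**
1. Target 6 ⇒ octol 5 by cutting the biaryl bond of the 9,10-dihydrophenanthrene (ring D, closed last): a ring A carbon adds to the keto tautomer of ring C and water is lost.
2. 5 ⇒ two molecules of piceatannol 3 by cutting the two benzylic C–aryl bonds: C5–ring C first (intermolecular, enantio-determining), then C11–ring B (closes seven-membered ring E). Both are Friedel–Crafts additions to para-quinone-methide-type cations made by protonating the stilbenes.
3. 3 ⇒ resveratrol 1 by ortho-hydroxylation.
4. Ring order: aromatic rings A, B, C and F come with the stilbenes; ring E (7) forms in step 2; ring D (6) forms in step 3. Net: 2 C14H12O4 → C28H22O7 + H2O, no redox change after step 1.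

Labels: ring A = resorcinol ring of the benzyl arm; ring B = catechol ring fused to ring E; ring C = central ring, from the resorcinol ring of the second piceatannol; ring F = pendant catechol. C5 and C11 are the two methines of 5 in dibenzo[a,d][7]annulene numbering (C5 between rings B and C, C11 carrying ring F).

Assumption: the biosynthesis is taken to be the redox-neutral, acid-type condensation of two piceatannol units with loss of one water.
Assumption: step 2 is written for the catalyst enantiomer that gives the (5R) centre.

**Step 1**
Reactants: 1 resveratrol
Product: 3 piceatannol, via ortho-quinone 2 (not isolated)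
Conditions: IBX (1.1 equiv), MeOH, −25 °C, 1 h; then aq. Na2S2O4, 0 °C to rt
Reagents that add atoms: IBX (2-iodoxybenzoic acid), O=C1OI(=O)(O)c2ccccc12
Why: IBX ortho-hydroxylation of a phenol (oxygen transfer from the pentavalent-iodine aryloxy intermediate to the ortho carbon, then collapse to the ortho-quinone) should occur at the 4'-hydroxystyryl ring, the most easily oxidised phenol of 1, and reduction by Na2S2O4 in the same flask returns the catechol before the quinone is attacked; no stereocentre is formed and the (E)-olefin is untouched.

**Step 2**
Reactants: 3 piceatannol (two molecules, one as electrophile and one as nucleophile)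
Product: 5 (5R,11S)-11-(3,4-dihydroxyphenyl)-5-[(3,5-dihydroxyphenyl)methyl]-10,11-dihydro-5H-dibenzo[a,d][7]annulene-2,3,6,8-tetrol, via open dimer 4 (not isolated)
Conditions: 3,3'-bis(2,4,6-triisopropylphenyl)-1,1'-binaphthalene-2,2'-diyl N-triflylphosphoramidate (C51H57F3NO5PS, 10 mol %, enantiomer giving the drawn configuration), EtOAc/PhCF3 1:1 (0.1 M), 25–40 °C, Ar, dark, 48 h
Reagents that add atoms: none
Why: Proposed new method: the strong chiral acid protonates the stilbene of one molecule of 3 at the carbon next to the resorcinol ring, giving a para-quinone-methide-type benzylic cation in a contact ion pair with the chiral anion; the resorcinol carbon ortho to the styryl group of a second molecule (C4 of its benzene-1,3-diol, hydrogen-bonded through its OH to the same anion) adds to one face in an asymmetric Friedel–Crafts hydroarylation that sets C5 as R; the styryl group of the resulting open dimer 4 is then protonated in the same way and trapped by the ring B carbon para to its 3-OH in a seven-membered Friedel–Crafts closure through a twist-boat with ring F pseudo-equatorial, which sets C11 as S (11-H cis to 5-H); the closest known reaction types are chiral phosphoric acid-catalysed 1,6-additions of phenols and indoles to para-quinone methides generated in situ, chiral-acid hydroarylation of hydroxystyrenes, and the racemic acid-mediated oligomerisation of hydroxystilbenes.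

**Step 3**
Reactants: 5 (5R,11S)-octol
Product: 6 target CNP0306974.1
Conditions: MsOH (1.0 equiv), HFIP, 40 °C, Ar
Reagents that add atoms: none
Why: Proposed new method: acid C-protonates ring C between its two hydroxyls to give a protonated cyclohexadienone whose carbonyl carbon (the C6–OH carbon, ortho to C5) is attacked by the ring A carbon ortho to the CH2 arm (ortho and para to the two ring A hydroxyls) in a six-membered Friedel–Crafts addition, and loss of water re-aromatises ring C to leave the biaryl bond of the 9,10-dihydrophenanthrene; the closest known reaction types are the acid-catalysed dehydrative arylation of phloroglucinol and naphthols through their keto tautomers and the Bucherer reaction; no new stereocentre is formed, and once ring D holds the C5 arm pseudo-equatorial the cis isomer with ring F pseudo-equatorial should also be the thermodynamic one if ring E opens and recloses.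

**Compound list**
1 | resveratrol, (E)-5-[2-(4-hydroxyphenyl)ethenyl]benzene-1,3-diol | Oc1ccc(/C=C/c2cc(O)cc(O)c2)cc1 | starting material
2 | ortho-quinone, (E)-4-[2-(3,5-dihydroxyphenyl)ethenyl]cyclohexa-3,5-diene-1,2-dione (not isolated) | O=C1C(=O)C=C(/C=C/c2cc(O)cc(O)c2)C=C1 | intermediate
3 | piceatannol, (E)-4-[2-(3,5-dihydroxyphenyl)ethenyl]benzene-1,2-diol | Oc1ccc(/C=C/c2cc(O)cc(O)c2)cc1O | intermediate
4 | open dimer, 4-[(1R)-1-(3,4-dihydroxyphenyl)-2-(3,5-dihydroxyphenyl)ethyl]-5-[(E)-2-(3,4-dihydroxyphenyl)ethenyl]benzene-1,3-diol (not isolated) | Oc1cc(O)cc(C[C@H](c2ccc(O)c(O)c2)c2c(O)cc(O)cc2/C=C/c2ccc(O)c(O)c2)c1 | intermediate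
5 | (5R,11S)-11-(3,4-dihydroxyphenyl)-5-[(3,5-dihydroxyphenyl)methyl]-10,11-dihydro-5H-dibenzo[a,d][7]annulene-2,3,6,8-tetrol (5-H and 11-H cis) | Oc1cc(O)cc(c1)C[C@@H]1c3cc(O)c(O)cc3[C@H](c3ccc(O)c(O)c3)Cc3cc(O)cc(O)c31 | intermediate
6 | target heptol CNP0306974.1: 5 with the ring A carbon ortho to the CH2 arm bonded to the former C6 of ring C in place of its OH (9,10-dihydrophenanthrene fused to the dibenzosuberane; R at the methine shared by rings D and E, S at the methine carrying ring F, the two methine hydrogens cis) | Oc1cc(O)c2c(c1)C[C@@H]1c3cc(O)c(O)cc3[C@H](c3ccc(O)c(O)c3)Cc3cc(O)cc-2c31 | target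

**Totals**
Total step count: 3. Longest linear sequence: 3 steps (1 → 3 → 5 → 6).

**Steps most likely to fail**

Step 2 is the most likely to fail. The cation can be captured by the olefin of the second stilbene or by the resorcinol carbon between the two hydroxyls, oligomers can form, facial control through a remote ion pair may be weak, and the C11 epimer may form. The fallback gives up asymmetric catalysis. It sets out from 3 and runs the same cascade with an achiral acid (MsOH, 20 mol %, EtOAc, 25 °C), under which C-alkylation of the resorcinol ring is reversible and mis-alkylated material can re-equilibrate. Racemic 5 is then separated by preparative chromatography on a chiral stationary phase into 5 and its mirror image, the (5S,11R)-octol F1. The route is rejoined at 5.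

Step 3 is next. Ring C may not be electrophilic enough as its keto tautomer. Alternatively, acid strong enough to ketonise it may cleave the C5–ring C bond by ipso-protonation (retro-Friedel–Crafts) and erode the stereochemistry before ring D closes. The fallback activates the C–OH carbon without acid, by a hydrogen-borrowing redox relay. It sets out from 5 with Pd/C (10 mol % Pd) and HCO2Na (0.2 equiv) in degassed dioxane/water at 110 °C. Ring C is transiently hydrogenated to the ring C cyclohexane-1,3-dione F2. Its vinylogous-acid carbonyl condenses with the ring A carbon, with loss of water, to give the ring C cyclohexenone F3 (a dihydro form of 6). The Pd/C then dehydrogenates F3 back to the arene, and the route is rejoined at 6. Transient reduction of ring A leads nowhere and reverses.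

Step 1 is the least risky of the three. IBX may also oxidise the resorcinol ring or over-oxidise the stilbene. The fallback replaces the hypervalent-iodine oxidation by whole-cell biocatalysis. It sets out from 1 with Escherichia coli cells expressing the two-component flavin-dependent 4-hydroxyphenylacetate 3-monooxygenase (HpaBC), air and glycerol in pH 7 buffer at 30 °C, which hydroxylates only the position ortho to the 4'-OH. It rejoins the route at 3 and passes through no new compound (F0).

**Further compounds**
F1 | step 2 | (5S,11R)-11-(3,4-dihydroxyphenyl)-5-[(3,5-dihydroxyphenyl)methyl]-10,11-dihydro-5H-dibenzo[a,d][7]annulene-2,3,6,8-tetrol (enantiomer of 5) | Oc1cc(O)cc(c1)C[C@H]1c3cc(O)c(O)cc3[C@@H](c3ccc(O)c(O)c3)Cc3cc(O)cc(O)c31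
F2 | step 3 | ring C cyclohexane-1,3-dione, the H2 adduct of 5 at ring C (mixture at the two new ring C methines, not isolated) | Oc1cc(O)cc(c1)C[C@@H]1c3cc(O)c(O)cc3[C@H](c3ccc(O)c(O)c3)CC3CC(=O)CC(=O)C31
F3 | step 3 | ring C cyclohex-2-enone with the former C6 bonded to ring A, a dihydro form of 6 (mixture at the two ring C methines, not isolated) | Oc1cc(O)c2c(c1)C[C@@H]1c3cc(O)c(O)cc3[C@H](c3ccc(O)c(O)c3)CC3CC(=O)C=C2C31
F0 | step 1 | none | none
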